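Four flasks with the same charges differ in temperature, and the question is which one holds the most product when the time is up.

| setting | Friday's | Tuesday's | Wednesday's | Monday's |
|---|---|---|---|---|
| substrate | 0.46 M | 0.46 M | 0.46 M | 0.46 M |
| partner | 0.506 M | 0.506 M | 0.506 M | 0.506 M |
| free catalyst | 17 mM | 17 mM | 17 mM | 17 mM |
| temperature | 15 °C | 0 °C | −30 °C | −15 °C |
| time | 40 min | 40 min | 40 min | 40 min |

- the flask with the highest amount of product, in percent of the substrate charged ("all alike" if they lie within 1.5 percentage points) (Friday's / Tuesday's / Wednesday's / Monday's / all alike)
- final product, as a percentage of the substrate charged, in Friday's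
- final product, as a percentage of the substrate charged, in Tuesday's
- final product, as a percentage of the substrate charged, in Wednesday's
- final product, as a percentage of the substrate charged, in Monday's

- at 0 °C the constants are as listed, elsewhere as the activation energies and enthalpies make them

    partner + free catalyst ⇌ catalyst intermediate A (K1 = 7.0 L mol⁻¹, k1 = 0.52 L mol⁻¹ s⁻¹, Ea1 = 55.0 kJ mol⁻¹, ΔH1 = −12.0 kJ mol⁻¹)
    catalyst intermediate A → catalyst intermediate B (k2 = 0.11 s⁻¹, Ea2 = 74.0 kJ mol⁻¹)
    substrate + catalyst intermediate B → catalyst intermediate C (k3 = 5.3 L mol⁻¹ s⁻¹, Ea3 = 49.0 kJ mol⁻¹)
    catalyst intermediate C → free catalyst + product (k4 = 2.8 s⁻¹, Ea4 = 55.0 kJ mol⁻¹)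
    partner → decomposed reagent (k5 = 0.0016 s⁻¹, Ea5 = 75.0 kJ mol⁻¹)
    (constants at 0 °C)

Partner binds free catalyst reversibly to give catalyst intermediate A, A turns into B, B takes up substrate to give C, and C releases product and free catalyst. Beside this cycle, partner decays by itself to decomposed reagent.

I start with Wednesday's, the coldest flask at −30 °C. There A turns into B at 0.00197 s⁻¹, while B meets substrate at 0.170 s⁻¹ and C falls apart at 0.141 s⁻¹, both far faster. So in Wednesday's the concentration that sets the rate is that of catalyst intermediate A, the resting state, and its change into B is the rate-limiting step. In Wednesday's, free catalyst is captured at 0.0133 s⁻¹, and A falls back at 0.00195 s⁻¹. From these the start follows: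

share of catalyst in A = capture / (capture + falling back + onward) = 77.2 %

starting rate = onward constant × share × catalyst charged = 1.55 mM min⁻¹

What I carry forward is the turnover time, the substrate charge divided by the starting rate of the cycle:

turnover time = 296 min

Wednesday's has 40 min, so the starting rate gives 13.5 %. I reckon with two things that slow it. The catalyst needs 0.970 min to fill A, a factor of 0.976. Partner also falls through decay, the cycle and what A holds, to about 0.445 M in mid-run, which lowers the share by a factor of 0.970. Together they give my figure for Wednesday's:

12.8 %

The turnover time is 39.9 min in Monday's, about the time given. It is 6.97 min in Tuesday's, well inside that time. In Tuesday's, then, the contest is for partner: at the start the cycle takes it 1.36 times as fast as decay does. Where Monday's falls against Tuesday's stays open in this short reckoning.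

The forecast gave 65 % for Friday's, 71.5 % for Tuesday's, 12.5 % for Wednesday's and 66 % for Monday's, and named Tuesday's, holding of the partner that “warming favours its loss”. The flasks give 65.1 % in Friday's, 72.2 % in Tuesday's, 12.5 % in Wednesday's and 66.2 % in Monday's, so Tuesday's holds the most.

Wednesday's ended at 12.5 % against my 12.8 % from a turnover time of 296 min. At 40.0 min in Wednesday's, the half-life of free catalyst by forward capture was 1.1 min, shorter than the 5.9 min of catalyst intermediate A by its change into B, and the catalyst stood 71.8 % as A, 26.3 % free, 0.952 % as B and 1.00 % as C.

The neighbour is Wednesday's with 0.043 M of free catalyst. Its turnover time, shortened in proportion to the catalyst charge, is 117 min, which gives 34.2 % before any slowing. That flask gives 30.4 %, less, with 61 % of its partner left.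

The rate constants belong to no real substance; no experiment stands behind them.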